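## Retrosynthetic overview
1. Disconnect the 3-O-feruloyl ester to the cis-flavan-3-ol **9** and 4-O-benzylferulic acid **12**. A non-reductive BCl3 debenzylation comes last so the cinnamate C=C survives.
2. Make **9**, with both C2 and C3 stereocentres, by a Ru-catalysed dynamic kinetic resolution (DKR) transfer hydrogenation of the racemising flavan-3-one **8**. This is the proposed new step.
3. Make **8** by Meinwald (hydride-shift) rearrangement of the flav-3-ene 3,4-epoxide **7**, which comes from the 2-aryl-2H-chromene **6**.
4. Form the C (pyran) ring from the A-ring phenol **2** and the B-ring cinnamaldehyde **5** (boronate-directed ortho-alkenylation, then oxa-6π electrocyclisation). The A and B rings are pre-formed, and the pyran ring is formed first.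

Assumptions:
- The target is (2R,3R), 2,3-cis, as encoded in the SMILES.
- All phenols are benzyl-protected.
- The (R,R)-Ru catalyst is assigned by analogy to acetophenone reduction and would be confirmed by screening both antipodes.

## Route

**Step 1**
Reactants: 1 phloroglucinol
Product: 2 3,5-bis(benzyloxy)phenol
Conditions: BnBr (1.9 equiv), K2CO3, acetone, reflux; chromatographic separation from the mono- and tri-benzyl ethers (about 40%)
Reagents that add atoms: benzyl bromide, BrCc1ccccc1
Why: Williamson etherification with statistical dibenzylation; no stereocentres.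

**Step 2**
Reactants: 3 3,4,5-tris(benzyloxy)benzaldehyde; 4 (formylmethylene)triphenylphosphorane
Product: 5 (E)-3-[3,4,5-tris(benzyloxy)phenyl]acrylaldehyde
Conditions: toluene, 100 °C
Reagents that add atoms: none
Why: Wittig olefination with a stabilised ylide gives the E-enal selectively.

**Step 3**
Reactants: 2 3,5-bis(benzyloxy)phenol; 5 the enal
Product: 6 (±)-5,7-bis(benzyloxy)-2-[3,4,5-tris(benzyloxy)phenyl]-2H-chromene
Conditions: PhB(OH)2 (1.2 equiv), AcOH (cat.), toluene, Dean–Stark, 110 °C
Reagents that add atoms: none (the boron reagent is only a mediator and leaves as boroxine/boric acid)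
Why: The aryl boronate directs ortho C-alkylation of the phenol by the aldehyde. Dehydration gives an o-quinone methide, which undergoes oxa-6π electrocyclisation (known 2H-chromene synthesis from phenols and enals). The two ortho positions of the phenol are equivalent, so only the 5,7-dibenzyloxy pattern forms. C2 is racemic and is not carried forward as a fixed stereocentre.

**Step 4**
Reactants: 6 chromene
Product: 7 (±)-trans-3,4-epoxy-5,7-bis(benzyloxy)-2-[3,4,5-tris(benzyloxy)phenyl]chroman (epoxide anti to the 2-aryl group)
Conditions: DMDO in acetone (about 0.08 M, 1.1 equiv), CH2Cl2, −20 °C, 30 min; concentrate cold and use crude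
Reagents that add atoms: dimethyldioxirane, CC1(C)OO1
Why: Prilezhaev-type epoxidation of the electron-rich 2H-chromene alkene under neutral conditions; the epoxide is acid-labile, so it is used without purification.

**Step 5**
Reactants: 7 epoxide
Product: 8 (±)-5,7-bis(benzyloxy)-2-[3,4,5-tris(benzyloxy)phenyl]chroman-3-one (flavan-3-one)
Conditions: BF3·OEt2 (10 mol%), CH2Cl2, −78 → 0 °C
Reagents that add atoms: none
Why: Meinwald rearrangement. Lewis-acid opening at C4 gives a cation strongly stabilised by the 5,7-dialkoxy A ring; a 1,2-hydride shift from C3 then gives the C3 ketone. No stereocentre is retained, and the ketone is stored under argon because C2–H is acidic.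

**Step 6**
Reactants: 8 racemic flavan-3-one
Product: 9 (2R,3R)-5,7-bis(benzyloxy)-2-[3,4,5-tris(benzyloxy)phenyl]chroman-3-ol (cis)
Conditions: RuCl[(R,R)-TsDPEN](p-cymene) (3 mol%), HCO2H/Et3N 5:2, CH2Cl2, 30 °C, 24 h
Reagents that add atoms: none (formic acid is only the hydrogen source; CO2 leaves)
Why: Noyori–Ikariya asymmetric transfer hydrogenation operating as a DKR.
Proposed new method: The C2–H of 8 is flanked by C=O, an aryl group and an aryloxy oxygen, so Et3N/HCO2H racemises it (via the enol) much faster than the ketone is reduced. The chiral Ru–H then reduces only one enantiomer of the equilibrating ketone by concerted outer-sphere H⁻/H⁺ transfer. It does so on the face anti to the bulky 2-aryl group, which places the OH cis to the aryl and sets both C2 and C3 as (2R,3R) in one operation. The closest known chemistry is DKR–ATH of α-aryl, α-alkoxy and α-aryloxy cyclic ketones, which has not been shown on 2-aryl-chroman-3-ones.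

**Step 7**
Reactants: 10 4-(benzyloxy)-3-methoxybenzaldehyde; 11 malonic acid
Product: 12 (E)-3-[4-(benzyloxy)-3-methoxyphenyl]acrylic acid
Conditions: pyridine, piperidine (cat.), 95 °C
Reagents that add atoms: none (malonic acid is the reactant)
Why: Doebner–Knoevenagel condensation with decarboxylation gives the E-cinnamic acid.

**Step 8**
Reactants: 9 cis-flavan-3-ol; 12 4-O-benzylferulic acid
Product: 13 (2R,3R)-hexa-O-benzyl epigallocatechin-3-O-ferulate
Conditions: EDC·HCl, DMAP, CH2Cl2, 0 °C → rt
Reagents that add atoms: none
Why: Steglich esterification at the secondary 3-OH; the C–O bond of the alcohol is untouched, so C3 configuration is retained and C2/C3 stay cis.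

**Step 9**
Reactants: 13 fully protected ester
Product: 14 epigallocatechin-3-O-ferulate (target)
Conditions: BCl3 (1 M in CH2Cl2, 24 equiv), pentamethylbenzene (18 equiv), CH2Cl2, −78 °C, 2 h; quench with MeOH at −78 °C; purify on Sephadex LH-20
Reagents that add atoms: none
Why: Chemoselective BCl3 cleavage of aryl benzyl ethers with a cation scavenger, not hydrogenolysis, which would reduce the cinnamate alkene. At −78 °C the aryl OMe, the ester, the E-alkene and the C2/C3 stereocentres are untouched.

## Compound list
1 | phloroglucinol | Oc1cc(O)cc(O)c1 | starting material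
2 | 3,5-bis(benzyloxy)phenol | Oc1cc(OCc2ccccc2)cc(OCc2ccccc2)c1 | intermediate
3 | 3,4,5-tris(benzyloxy)benzaldehyde | O=Cc1cc(OCc2ccccc2)c(OCc2ccccc2)c(OCc2ccccc2)c1 | starting material
4 | (formylmethylene)triphenylphosphorane | O=CC=P(c1ccccc1)(c1ccccc1)c1ccccc1 | starting material
5 | (E)-3-[3,4,5-tris(benzyloxy)phenyl]acrylaldehyde | O=C/C=C/c1cc(OCc2ccccc2)c(OCc2ccccc2)c(OCc2ccccc2)c1 | intermediate
6 | (±)-5,7-bis(benzyloxy)-2-[3,4,5-tris(benzyloxy)phenyl]-2H-chromene | c1(OCc5ccccc5)cc(OCc5ccccc5)c2C=CC(c3cc(OCc4ccccc4)c(OCc4ccccc4)c(OCc4ccccc4)c3)Oc2c1 | intermediate (racemic)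
7 | (±)-trans-3,4-epoxide of 6 (one enantiomer drawn) | c1(OCc5ccccc5)cc(OCc5ccccc5)c2[C@@H]6O[C@@H]6[C@@H](c3cc(OCc4ccccc4)c(OCc4ccccc4)c(OCc4ccccc4)c3)Oc2c1 | intermediate (racemic)
8 | (±)-5,7-bis(benzyloxy)-2-[3,4,5-tris(benzyloxy)phenyl]chroman-3-one | O=C1Cc2c(OCc5ccccc5)cc(OCc5ccccc5)cc2OC1c1cc(OCc3ccccc3)c(OCc3ccccc3)c(OCc3ccccc3)c1 | intermediate (C2 epimerising)
9 | (2R,3R)-5,7-bis(benzyloxy)-2-[3,4,5-tris(benzyloxy)phenyl]chroman-3-ol | O[C@@H]1Cc2c(OCc3ccccc3)cc(OCc3ccccc3)cc2O[C@@H]1c1cc(OCc2ccccc2)c(OCc2ccccc2)c(OCc2ccccc2)c1 | intermediate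
10 | 4-(benzyloxy)-3-methoxybenzaldehyde | O=Cc1ccc(OCc2ccccc2)c(OC)c1 | starting material
11 | malonic acid | OC(=O)CC(=O)O | starting material
12 | (E)-3-[4-(benzyloxy)-3-methoxyphenyl]acrylic acid | OC(=O)/C=C/c1ccc(OCc2ccccc2)c(OC)c1 | intermediate
13 | (2R,3R)-hexa-O-benzyl epigallocatechin-3-O-ferulate | COc1cc(/C=C/C(=O)O[C@@H]2Cc3c(OCc4ccccc4)cc(OCc4ccccc4)cc3O[C@@H]2c2cc(OCc3ccccc3)c(OCc3ccccc3)c(OCc3ccccc3)c2)ccc1OCc1ccccc1 | intermediate
14 | epigallocatechin-3-O-ferulate | COc1cc(/C=C/C(=O)O[C@@H]2Cc3c(O)cc(O)cc3O[C@@H]2c2cc(O)c(O)c(O)c2)ccc1O | target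

## Totals
Total steps: 9. Longest linear sequence: 7 (Steps 1, 3, 4, 5, 6, 8, 9; the Step 2 route gives the same count).

## Three steps most likely to fail
1. **Step 6 (proposed new DKR–ATH).** The risks are low cis/trans selectivity or ee, and decomposition of the air-sensitive flavan-3-one.
   - Fallback: reduce 8 with L-Selectride to racemic cis-9, which is cis-selective because the bulky hydride attacks anti to the 2-aryl group. Then resolve (±)-9 by chiral-phase preparative HPLC or CAL-B kinetic resolution (maximum 50% yield). All other steps stay the same, and only known chemistry is used.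
2. **Step 3 (chromene formation from a cinnamaldehyde).** Yields may be low, or the 4-position of the phenol may react competitively.
   - Fallback: Claisen–Schmidt condensation of 2-hydroxy-4,6-bis(benzyloxy)benzaldehyde with 3,4,5-tris(benzyloxy)acetophenone gives the 2-hydroxychalcone. Luche reduction to the allylic alcohol, then acid-catalysed dehydrative cyclisation, gives **6** by a different bond-forming sequence.
3. **Step 9 (global BCl3 debenzylation).** Six benzyl groups must be removed without epimerisation at C2, ionisation of the C2–O bond, or ester cleavage.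
   - Fallback: re-run Steps 1–8 with TBS-protected phenols (3,5-bis(TBSO)phenol, tris-TBSO-cinnamaldehyde, 4-TBSO-ferulic acid). Remove all silyl groups at the end with HF·pyridine or AcOH-buffered TBAF, which leaves the cinnamate and the flavan ring intact.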